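**Plan**
Ring letters: A is the formyl-bearing benzene, B the benzene of the chromanone, C the seven-membered lactone ring, D the dihydropyranone.
Retrosynthesis: the lactone C(=O)–O7 bond of ring C is cut first. Ring A is then taken apart at A-C1–A-C2, A-C3–A-C4 and A-C4–A-C5 into an alkynyl ether on O6 of ring B and an ester-bearing isopropenylketene that comes from a diazo keto ester.
Enabling feature: ring A (A-C1 carboxyl, A-C2 aryl ether O, A-C3 CHO, A-C4 OH, A-C5 H, A-C6 CH3) is hexasubstituted, with the A-C4 phenol and the A-C2 ether oxygen meta to each other around the carbon substituent at A-C3 and the carboxyl para to the phenol; a vinylketene and an alkynyl ether give exactly this pattern.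
Forward: rings B and D from 2,4-dihydroxy-6-methylbenzaldehyde (Dakin oxidation, acylation/oxa-Michael), PMB on O7, alkynylation of O6, ring A by benzannulation, CH2OSi to CHO, acid deprotection, ring C by lactonisation last.
Stereochemistry: the target has no stereocentre; the carbinol carbon of 14 and the quaternary carbon of 17 are racemic and are destroyed on the way.

Key step: step 9

Remark: O7 of ring B is carried as a 4-methoxybenzyl (PMB) ether, because an aryl silyl ether beside the free O6 phenol would migrate between the catechol oxygens under the basic coupling conditions; PMB then falls together with the tert-butyl ester in acid.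

**Route**

Step 1
Reactants: 1 2,4-dihydroxy-6-methylbenzaldehyde
Product: 3 6-methylbenzene-1,2,4-triol, via aryl formate 2 (not isolated)
Conditions: 30% H2O2, B(OH)3, H2SO4 (cat.), THF, 23 °C; work-up under argon, used crude
Reagents that add atoms: hydrogen peroxide, OO
Why: Dakin oxidation: hydrogen peroxide adds to the aldehyde activated by its ortho and para hydroxyls, the electron-rich aryl group migrates to oxygen (Baeyer–Villiger type) and formate 2 is hydrolysed in the acidic medium, while boric acid ties up the new catechol and shields it from further oxidation.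

Step 2
Reactants: 3 6-methylbenzene-1,2,4-triol; 4 3-methylbut-2-enoic acid
Product: 6 6,7-dihydroxy-2,2,5-trimethylchroman-4-one, via hydroxyaryl enone 5 (not isolated)
Conditions: P2O5/MeSO3H (1:10 w/w), 70 °C, argon
Reagents that add atoms: none
Why: Friedel–Crafts acylation at C5 of the triol (ortho to O4, para to O2, the site acylated in hydroxyquinols and 3,4-dialkoxyphenols), followed by intramolecular oxa-Michael addition of the O4 hydroxyl to enone 5, is the standard one-pot entry to 2,2-dimethylchroman-4-ones.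

Step 3
Reactants: 6 6,7-dihydroxy-2,2,5-trimethylchroman-4-one
Product: 7 6-hydroxy-7-[(4-methoxyphenyl)methoxy]-2,2,5-trimethylchroman-4-one
Conditions: PMBCl (1.05 equiv), K2CO3 (1.1 equiv), DMF, 23 °C
Reagents that add atoms: 4-methoxybenzyl chloride, COc1ccc(CCl)cc1
Why: Williamson etherification under substrate control: the O7 hydroxyl is para to the C4 carbonyl and so the more acidic and less hindered of the two (O6 lies between the methyl group and O7), and one equivalent of carbonate should alkylate it selectively, as in the 4-O-alkylation of 3,4-dihydroxyaryl ketones.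

Step 4
Reactants: 8 (tert-butyldimethylsilyloxy)acetaldehyde
Product: 9 tert-butyl[(3,3-dibromoprop-2-en-1-yl)oxy]dimethylsilane
Conditions: CBr4 (2 equiv), PPh3 (4 equiv), CH2Cl2, 0 °C
Reagents that add atoms: carbon tetrabromide, BrC(Br)(Br)Br
Why: Ramirez dibromo-olefination (first stage of the Corey–Fuchs sequence): Ph3P=CBr2 formed from CBr4 and PPh3 undergoes a Wittig reaction with the aldehyde, and the silyl ether survives at 0 °C.

Step 5
Reactants: 7 6-hydroxy-7-[(4-methoxyphenyl)methoxy]-2,2,5-trimethylchroman-4-one; 9 tert-butyl[(3,3-dibromoprop-2-en-1-yl)oxy]dimethylsilane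
Product: 10 6-{[(1Z)-1-bromo-3-(tert-butyldimethylsilyloxy)prop-1-en-1-yl]oxy}-7-[(4-methoxyphenyl)methoxy]-2,2,5-trimethylchroman-4-one
Conditions: CuI (10 mol%), 2,2'-bipyridine (20 mol%), K3PO4 (3 equiv), 9 (1.5 equiv), toluene, 110 °C
Reagents that add atoms: none
Why: Copper-catalysed Ullmann-type C–O coupling of a phenol with a 1,1-dibromoalkene, which takes place at the less hindered C–Br bond trans to the chain and stops at the monoether, so that bromine ends cis to the CH2OTBS group and anti to the vinylic hydrogen (Z isomer).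

Step 6
Reactants: 10 6-{[(1Z)-1-bromo-3-(tert-butyldimethylsilyloxy)prop-1-en-1-yl]oxy}-7-[(4-methoxyphenyl)methoxy]-2,2,5-trimethylchroman-4-one
Product: 11 6-{[3-(tert-butyldimethylsilyloxy)prop-1-yn-1-yl]oxy}-7-[(4-methoxyphenyl)methoxy]-2,2,5-trimethylchroman-4-one
Conditions: KOtBu (2.2 equiv), 1,4-dioxane, 23 °C
Reagents that add atoms: none
Why: Anti E2 dehydrobromination of the α-bromo enol ether by tert-butoxide gives the alkynyl ether; the hindered aryl ketone is at most reversibly enolised and the PMB and alkyl TBS ethers are inert to the base.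

Step 7
Reactants: 12 tert-butyl diazoacetate; 13 2-methylprop-2-enal (methacrolein)
Product: 14 tert-butyl 2-diazo-3-hydroxy-4-methylpent-4-enoate (racemic)
Conditions: DBU (20 mol%), MeCN, 0 °C
Reagents that add atoms: none
Why: Base-catalysed aldol-type 1,2-addition of the diazoacetate α-carbon to the aldehyde with retention of the diazo group, run cold so that dipolar cycloaddition to the enal stays slow; the carbinol centre forms as a racemate and is removed in step 8.

Step 8
Reactants: 14 tert-butyl 2-diazo-3-hydroxy-4-methylpent-4-enoate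
Product: 15 tert-butyl 2-diazo-4-methyl-3-oxopent-4-enoate
Conditions: Dess–Martin periodinane (1.2 equiv), CH2Cl2, 0 to 23 °C
Reagents that add atoms: none
Why: Dess–Martin oxidation of a β-hydroxy α-diazo ester to the 2-diazo-1,3-keto ester, a standard transformation in which the acceptor-stabilised diazo group tolerates the oxidant and the acetic acid released.

Step 9
Reactants: 11 6-{[3-(tert-butyldimethylsilyloxy)prop-1-yn-1-yl]oxy}-7-[(4-methoxyphenyl)methoxy]-2,2,5-trimethylchroman-4-one; 15 tert-butyl 2-diazo-4-methyl-3-oxopent-4-enoate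
Product: 20 tert-butyl 3-[(tert-butyldimethylsilyloxy)methyl]-4-hydroxy-2-({7-[(4-methoxyphenyl)methoxy]-2,2,5-trimethyl-4-oxochroman-6-yl}oxy)-6-methylbenzoate, via vinylketene 16 (not isolated), via cyclobutenone 17 (not isolated), via dienylketene 18 (not isolated), via cyclohexadienone 19 (not isolated)
Conditions: 15 (1.5 equiv) added over 4 h to 11 in degassed o-xylene, 144 °C; then 1 h
Reagents that add atoms: none
Why: Proposed new method: thermal loss of N2 from 15 with 1,2-shift of the isopropenyl group (Wolff rearrangement) should give vinylketene 16, whose carbonyl carbon is attacked by the silyloxymethyl-bearing carbon of the alkynyl ether, so that [2+2] closure to cyclobutenone 17 forms A-C3–A-C4 and A-C1–A-C2. Four-electron ring opening of 17 gives dienylketene 18, and ring A is closed by thermal six-electron (disrotatory) electrocyclisation between the ketene carbon and the isopropenyl CH2 (A-C4–A-C5), after which cyclohexadienone 19 tautomerises to phenol 20. The closest known reaction type is the benzannulation of vinylketenes (from Wolff rearrangement of unsaturated α-diazo ketones or from cyclobutenones) with alkynyl ethers and ynamides, combined with the thermal Wolff rearrangement of 2-diazo-1,3-dicarbonyl compounds; the ester on the ketene is the untested element. No stereocentre results, because the quaternary carbon of 17 is lost on ring opening and the dienylketene isomer that cannot close returns through reversible ring closure. The step needs [2+2] addition to win over hetero-[4+2] addition (a pyranone): the bulky, weakly nucleophilic tert-butyl ester carbonyl is a poor terminus for that closure, and slow addition keeps the ketene dilute beside the alkyne. The regiochemistry follows the polarisation of the alkynyl ether, which places aryloxy at A-C2, the alkyne substituent at A-C3, the ketene oxygen at A-C4, the ester at A-C1 and the isopropenyl methyl at A-C6.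

Step 10
Reactants: 20 tert-butyl 3-[(tert-butyldimethylsilyloxy)methyl]-4-hydroxy-2-({7-[(4-methoxyphenyl)methoxy]-2,2,5-trimethyl-4-oxochroman-6-yl}oxy)-6-methylbenzoate
Product: 21 tert-butyl 4-hydroxy-3-(hydroxymethyl)-2-({7-[(4-methoxyphenyl)methoxy]-2,2,5-trimethyl-4-oxochroman-6-yl}oxy)-6-methylbenzoate
Conditions: Bu4NF (1.2 equiv), AcOH (1.2 equiv), THF, 0 to 23 °C
Reagents that add atoms: none
Why: Fluoride-mediated desilylation of the primary benzylic TBS ether, buffered with acetic acid so that the phenol is not exposed to basic fluoride; tert-butyl ester, PMB ether and ketone are untouched.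

Step 11
Reactants: 21 tert-butyl 4-hydroxy-3-(hydroxymethyl)-2-({7-[(4-methoxyphenyl)methoxy]-2,2,5-trimethyl-4-oxochroman-6-yl}oxy)-6-methylbenzoate
Product: 22 tert-butyl 3-formyl-4-hydroxy-2-({7-[(4-methoxyphenyl)methoxy]-2,2,5-trimethyl-4-oxochroman-6-yl}oxy)-6-methylbenzoate
Conditions: activated MnO2 (15 equiv), CH2Cl2, 23 °C
Reagents that add atoms: none
Why: Chemoselective MnO2 oxidation of the benzylic (salicyl) alcohol to the salicylaldehyde, which is stabilised by hydrogen bonding to the A-C4 phenol; the position para to that phenol carries the ester, so quinone formation is not available.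

Step 12
Reactants: 22 tert-butyl 3-formyl-4-hydroxy-2-({7-[(4-methoxyphenyl)methoxy]-2,2,5-trimethyl-4-oxochroman-6-yl}oxy)-6-methylbenzoate
Product: 23 3-formyl-4-hydroxy-2-[(7-hydroxy-2,2,5-trimethyl-4-oxochroman-6-yl)oxy]-6-methylbenzoic acid
Conditions: TFA/CH2Cl2 (1:4), anisole (10 equiv), 0 to 23 °C
Reagents that add atoms: none
Why: Acidolysis by alkyl–oxygen cleavage: the tert-butyl ester loses isobutene (unaffected by the two ortho substituents that shield the carbonyl) and the PMB ether loses the 4-methoxybenzyl cation, which anisole captures by Friedel–Crafts alkylation; aldehyde, ketone and diaryl ether are stable to TFA.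

Step 13
Reactants: 23 3-formyl-4-hydroxy-2-[(7-hydroxy-2,2,5-trimethyl-4-oxochroman-6-yl)oxy]-6-methylbenzoic acid
Product: 25 mollicellin A, via mixed anhydride 24 (not isolated)
Conditions: (CF3CO)2O (3 equiv), toluene (0.005 M), 0 to 23 °C; aq. NaHCO3/MeOH work-up
Reagents that add atoms: none
Why: Lactonisation through aroyl trifluoroacetate 24 (the trifluoroacetic anhydride method used for depsides and depsidones): the di-ortho-substituted acid is activated as the mixed anhydride and captured intramolecularly by the O7 phenol, closing the seven-membered ring C under dilution, and any aryl trifluoroacetate formed is cleaved in the bicarbonate work-up.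

**Compound list**
1 | 2,4-dihydroxy-6-methylbenzaldehyde | Cc1cc(O)cc(O)c1C=O | starting material
2 | 2,4-dihydroxy-6-methylphenyl formate | Cc1cc(O)cc(O)c1OC=O | intermediate
3 | 6-methylbenzene-1,2,4-triol | Cc1cc(O)cc(O)c1O | intermediate
4 | 3-methylbut-2-enoic acid | CC(C)=CC(=O)O | starting material
5 | 3-methyl-1-(3,4,6-trihydroxy-2-methylphenyl)but-2-en-1-one | CC(C)=CC(=O)c1c(C)c(O)c(O)cc1O | intermediate
6 | 6,7-dihydroxy-2,2,5-trimethylchroman-4-one | Cc1c(O)c(O)cc2OC(C)(C)CC(=O)c12 | intermediate
7 | 6-hydroxy-7-[(4-methoxyphenyl)methoxy]-2,2,5-trimethylchroman-4-one | Cc1c(O)c(OCc3ccc(OC)cc3)cc2OC(C)(C)CC(=O)c12 | intermediate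
8 | (tert-butyldimethylsilyloxy)acetaldehyde | O=CCO[Si](C)(C)C(C)(C)C | starting material
9 | tert-butyl[(3,3-dibromoprop-2-en-1-yl)oxy]dimethylsilane | BrC(Br)=CCO[Si](C)(C)C(C)(C)C | intermediate
10 | 6-{[(1Z)-1-bromo-3-(tert-butyldimethylsilyloxy)prop-1-en-1-yl]oxy}-7-[(4-methoxyphenyl)methoxy]-2,2,5-trimethylchroman-4-one | Cc1c(O/C(Br)=C/CO[Si](C)(C)C(C)(C)C)c(OCc3ccc(OC)cc3)cc2OC(C)(C)CC(=O)c12 | intermediate
11 | 6-{[3-(tert-butyldimethylsilyloxy)prop-1-yn-1-yl]oxy}-7-[(4-methoxyphenyl)methoxy]-2,2,5-trimethylchroman-4-one | Cc1c(OC#CCO[Si](C)(C)C(C)(C)C)c(OCc3ccc(OC)cc3)cc2OC(C)(C)CC(=O)c12 | intermediate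
12 | tert-butyl diazoacetate | [N-]=[N+]=CC(=O)OC(C)(C)C | starting material
13 | 2-methylprop-2-enal (methacrolein) | CC(=C)C=O | starting material
14 | tert-butyl 2-diazo-3-hydroxy-4-methylpent-4-enoate (racemic) | CC(=C)C(O)C(=[N+]=[N-])C(=O)OC(C)(C)C | intermediate
15 | tert-butyl 2-diazo-4-methyl-3-oxopent-4-enoate | CC(=C)C(=O)C(=[N+]=[N-])C(=O)OC(C)(C)C | intermediate
16 | tert-butyl 3-methyl-2-(oxomethylidene)but-3-enoate (the ester-bearing isopropenylketene) | CC(=C)C(=C=O)C(=O)OC(C)(C)C | intermediate
17 | tert-butyl 3-[(tert-butyldimethylsilyloxy)methyl]-2-({7-[(4-methoxyphenyl)methoxy]-2,2,5-trimethyl-4-oxochroman-6-yl}oxy)-4-oxo-1-(prop-1-en-2-yl)cyclobut-2-ene-1-carboxylate (racemic) | O=C1C(CO[Si](C)(C)C(C)(C)C)=C(Oc2c(C)c3C(=O)CC(C)(C)Oc3cc2OCc4ccc(OC)cc4)C1(C(C)=C)C(=O)OC(C)(C)C | intermediate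
18 | tert-butyl (2Z)-4-[(tert-butyldimethylsilyloxy)methyl]-3-({7-[(4-methoxyphenyl)methoxy]-2,2,5-trimethyl-4-oxochroman-6-yl}oxy)-5-oxo-2-(prop-1-en-2-yl)penta-2,4-dienoate (dienylketene) | O=C=C(CO[Si](C)(C)C(C)(C)C)/C(Oc2c(C)c3C(=O)CC(C)(C)Oc3cc2OCc4ccc(OC)cc4)=C(\C(C)=C)C(=O)OC(C)(C)C | intermediate
19 | tert-butyl 5-[(tert-butyldimethylsilyloxy)methyl]-6-({7-[(4-methoxyphenyl)methoxy]-2,2,5-trimethyl-4-oxochroman-6-yl}oxy)-2-methyl-4-oxocyclohexa-1,5-diene-1-carboxylate | O=C1CC(C)=C(C(=O)OC(C)(C)C)C(Oc2c(C)c3C(=O)CC(C)(C)Oc3cc2OCc4ccc(OC)cc4)=C1CO[Si](C)(C)C(C)(C)C | intermediate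
20 | tert-butyl 3-[(tert-butyldimethylsilyloxy)methyl]-4-hydroxy-2-({7-[(4-methoxyphenyl)methoxy]-2,2,5-trimethyl-4-oxochroman-6-yl}oxy)-6-methylbenzoate | Cc1cc(O)c(CO[Si](C)(C)C(C)(C)C)c(Oc2c(C)c3C(=O)CC(C)(C)Oc3cc2OCc4ccc(OC)cc4)c1C(=O)OC(C)(C)C | intermediate
21 | tert-butyl 4-hydroxy-3-(hydroxymethyl)-2-({7-[(4-methoxyphenyl)methoxy]-2,2,5-trimethyl-4-oxochroman-6-yl}oxy)-6-methylbenzoate | Cc1cc(O)c(CO)c(Oc2c(C)c3C(=O)CC(C)(C)Oc3cc2OCc4ccc(OC)cc4)c1C(=O)OC(C)(C)C | intermediate
22 | tert-butyl 3-formyl-4-hydroxy-2-({7-[(4-methoxyphenyl)methoxy]-2,2,5-trimethyl-4-oxochroman-6-yl}oxy)-6-methylbenzoate | Cc1cc(O)c(C=O)c(Oc2c(C)c3C(=O)CC(C)(C)Oc3cc2OCc4ccc(OC)cc4)c1C(=O)OC(C)(C)C | intermediate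
23 | 3-formyl-4-hydroxy-2-[(7-hydroxy-2,2,5-trimethyl-4-oxochroman-6-yl)oxy]-6-methylbenzoic acid | Cc1cc(O)c(C=O)c(Oc2c(C)c3C(=O)CC(C)(C)Oc3cc2O)c1C(=O)O | intermediate
24 | 3-formyl-4-hydroxy-2-[(7-hydroxy-2,2,5-trimethyl-4-oxochroman-6-yl)oxy]-6-methylbenzoic trifluoroacetic anhydride | Cc1cc(O)c(C=O)c(Oc2c(C)c3C(=O)CC(C)(C)Oc3cc2O)c1C(=O)OC(=O)C(F)(F)F | intermediate
25 | mollicellin A | Cc1cc(O)c(C=O)c2c1C(=O)Oc1cc3c(c(C)c1O2)C(=O)CC(C)(C)O3 | target

**Step count**
Total: 13 steps. Longest linear sequence: 10 steps (1, 2, 3, 5, 6, 9, 10, 11, 12, 13).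

**Steps most likely to fail**

1. Step 9 (benzannulation). The ester carbonyl of the ketene may close onto the alkynyl ether in a hetero-[4+2] sense instead of C–C closure to the cyclobutenone. The ketene may also dimerise or acylate the product phenol, and the tert-butyl ester may lose isobutene at 144 °C.
Fallback (sets out from 7, returns at 23; known reactions only): the diaryl ether is made by nucleophilic aromatic substitution on a preformed ring A. Commercial 2,6-difluoro-4-methylbenzaldehyde is protected as 2-(2,6-difluoro-4-methylphenyl)-1,3-dioxolane F1 (ethylene glycol, TsOH, toluene, reflux). F1 is lithiated ortho to fluorine, where the two free ring positions are equivalent (sec-BuLi, THF, −78 °C), and trapped with Boc2O to give tert-butyl 3-(1,3-dioxolan-2-yl)-2,4-difluoro-6-methylbenzoate F2. Dilute HCl in THF should release tert-butyl 2,4-difluoro-3-formyl-6-methylbenzoate F3. 4-Methoxybenzyl alcohol with NaH (THF, 0 °C) should displace the less hindered fluoride, para to the ester, to give tert-butyl 2-fluoro-3-formyl-4-[(4-methoxyphenyl)methoxy]-6-methylbenzoate F4. The phenoxide of 7 (Cs2CO3, DMF, 60 °C) then displaces the remaining fluoride, which is activated by the ortho formyl and ortho ester groups, to give tert-butyl 3-formyl-4-[(4-methoxyphenyl)methoxy]-2-({7-[(4-methoxyphenyl)methoxy]-2,2,5-trimethyl-4-oxochroman-6-yl}oxy)-6-methylbenzoate F5. TFA with anisole removes both PMB groups and the tert-butyl group and delivers 23.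

2. Step 5 (C–O coupling). Coupling may be slow at a phenol flanked by a methyl and a benzyloxy group, and the dibromoalkene may be consumed by elimination or by double coupling to a ketene acetal.
Fallback (sets out from 7, returns at 11): addition–elimination with trichloroethylene (K2CO3, DMF, 70 °C) should give 6-{[(E)-1,2-dichloroethenyl]oxy}-7-[(4-methoxyphenyl)methoxy]-2,2,5-trimethylchroman-4-one F6. The ketone is masked in the flask as its lithium enolate (LiN(SiMe3)2, THF, −78 °C); n-BuLi (2.3 equiv) then converts the dichlorovinyl ether into the lithium aryloxyacetylide, which is trapped with formaldehyde to give 6-[(3-hydroxyprop-1-yn-1-yl)oxy]-7-[(4-methoxyphenyl)methoxy]-2,2,5-trimethylchroman-4-one F7. Silylation (TBSCl, imidazole, DMF) gives 11.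

3. Step 2 (acylation/cyclisation). Conjugate alkylation of the arene by the unsaturated acid with lactonisation to a 4,4-dimethylchroman-2-one, acylation at the carbon between O2 and O4, and air oxidation of the triol may all compete.
Fallback (sets out from 3, returns at 6): C-acetylation of 3 with acetic acid and BF3·OEt2 (80 °C) should give 1-(3,4,6-trihydroxy-2-methylphenyl)ethan-1-one F8, with no conjugate acceptor present. Kabbe condensation of F8 with acetone and pyrrolidine (ethanol, reflux, argon) then builds the 2,2-dimethylchromanone 6 by aldol condensation and oxa-Michael closure.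

**Further compounds**
F1 | step 9 | 2-(2,6-difluoro-4-methylphenyl)-1,3-dioxolane | Cc1cc(F)c(C2OCCO2)c(F)c1
F2 | step 9 | tert-butyl 3-(1,3-dioxolan-2-yl)-2,4-difluoro-6-methylbenzoate | Cc1cc(F)c(C2OCCO2)c(F)c1C(=O)OC(C)(C)C
F3 | step 9 | tert-butyl 2,4-difluoro-3-formyl-6-methylbenzoate | Cc1cc(F)c(C=O)c(F)c1C(=O)OC(C)(C)C
F4 | step 9 | tert-butyl 2-fluoro-3-formyl-4-[(4-methoxyphenyl)methoxy]-6-methylbenzoate | Cc1cc(OCc2ccc(OC)cc2)c(C=O)c(F)c1C(=O)OC(C)(C)C
F5 | step 9 | tert-butyl 3-formyl-4-[(4-methoxyphenyl)methoxy]-2-({7-[(4-methoxyphenyl)methoxy]-2,2,5-trimethyl-4-oxochroman-6-yl}oxy)-6-methylbenzoate | Cc1cc(OCc2ccc(OC)cc2)c(C=O)c(Oc2c(C)c3C(=O)CC(C)(C)Oc3cc2OCc4ccc(OC)cc4)c1C(=O)OC(C)(C)C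
F6 | step 5 | 6-{[(E)-1,2-dichloroethenyl]oxy}-7-[(4-methoxyphenyl)methoxy]-2,2,5-trimethylchroman-4-one | Cc1c(O/C(Cl)=C\Cl)c(OCc3ccc(OC)cc3)cc2OC(C)(C)CC(=O)c12
F7 | step 5 | 6-[(3-hydroxyprop-1-yn-1-yl)oxy]-7-[(4-methoxyphenyl)methoxy]-2,2,5-trimethylchroman-4-one | Cc1c(OC#CCO)c(OCc3ccc(OC)cc3)cc2OC(C)(C)CC(=O)c12
F8 | step 2 | 1-(3,4,6-trihydroxy-2-methylphenyl)ethan-1-one | CC(=O)c1c(C)c(O)c(O)cc1O
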